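**Strategy.** The pyran ring is taken apart at C4–C4a and C2–C3, which leaves an O-aryl oxocarbenium ion of acetone and a two-carbon enol ether. The benzo ring of the chromene (ring B) is a 2,6-dioxygenated benzoyl unit, so the acetonide of 2,6-dihydroxybenzoic acid already holds O1, C2 with both methyl groups and the future ketone carbon on C8. Lewis-acid opening of this dioxinone, addition of ethyl vinyl ether, ring closure onto C4a (para to the C7 oxygen) and loss of ethanol give the chromene acid in one operation. An aryl ester with a bromohydroquinone and a bromine–lithium exchange with O-to-C acyl shift then build the crowded benzophenone.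

Key step: step 2

Remark: compounds 1, 3 and 7 are taken as purchasable. The target has no stereogenic centre, so no step has to control configuration. Chromene numbering (O1, C2, C3, C4, C4a, C5–C8, C8a) is used for ring B; ring A is the formyl-bearing arene.

Step 1
Reactants: 1 5-hydroxy-2,2-dimethyl-4H-1,3-benzodioxin-4-one
Product: 2 5-(tert-butyldimethylsilyloxy)-2,2-dimethyl-4H-1,3-benzodioxin-4-one
Conditions: TBSCl (1.3 equiv), imidazole (2.5 equiv), DMF, rt
Reagents that add atoms: tert-butyldimethylsilyl chloride, CC(C)(C)[Si](C)(C)Cl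
Why: Silyl ether formation with imidazole-activated TBSCl caps the phenol, which then cannot form a mixed acetal with the vinyl ether in step 2 and stays protected until the last step.

Step 2
Reactants: 2 5-(tert-butyldimethylsilyloxy)-2,2-dimethyl-4H-1,3-benzodioxin-4-one; 3 ethyl vinyl ether
Product: 6 7-(tert-butyldimethylsilyloxy)-2,2-dimethyl-2H-chromene-8-carboxylic acid, via O-aryl oxocarbenium triflate 4 (not isolated), via 4-ethoxychroman trimethylsilyl ester 5 (not isolated)
Conditions: TMSOTf (2.2 equiv), 2,6-di-tert-butyl-4-methylpyridine (2.5 equiv), CH2Cl2, −78 °C, slow addition of 3 (1.3 equiv), then −78 → 0 °C; aq. NaH2PO4 work-up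
Reagents that add atoms: none
Why: Proposed new method: TMSOTf should silylate the lactone carbonyl of 2, a cyclic α-acyloxy ether, so that the acetal C–O(acyl) bond ionises with the silyl carboxylate as leaving group to the O-aryl oxocarbenium ion 4, a cationic 2-oxadiene; ethyl vinyl ether adds through its CH2 carbon to the cationic carbon (C2–C3), the resulting ethoxycarbenium ion is captured by the arene (C4–C4a) to give chroman 5, and TMSOTf-mediated E1 loss of ethanol from the doubly oxygen-stabilised benzylic position leaves the C3=C4 double bond. The closest known reaction types are the oxa-Povarov reaction (formal [4+2] of O-aryl oxocarbenium ions with alkenes to chromans), the original Povarov reaction with ethyl vinyl ether, and the Lewis-acid ionisation of α-acyloxy ethers and of 1,3-dioxan-4-ones at the acetal carbon followed by addition of enol ethers; new here are the salicylate acetonide as the cation source and the ketone-derived cation. The pyran ring is closed by a stepwise polar [4+2] annulation whose second bond forms in a six-membered Friedel–Crafts closure (6-exo-trig at the ethoxycarbenium carbon, arene π bond endo). The only stereocentre formed, C4 of 5, is racemic and is erased by the elimination, so no stereocontrol is required. The step needs ionisation towards the aryl rather than the acyl oxygen, which the better carboxylate leaving group and the lack of stabilisation in an acyloxycarbenium ion secure, and ring closure at a single carbon, which is secured because the other position ortho to O1 carries the carboxyl group while the free one is also para to the silyloxy group. Slow addition of 3 at low temperature and the hindered pyridine, which removes triflic acid, are meant to keep the vinyl ether from cationic oligomerisation.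

Step 3
Reactants: 7 1-bromo-2,5-dimethoxy-4-methylbenzene
Product: 8 2-bromo-5-methylbenzene-1,4-diol
Conditions: BBr3 (2.5 equiv), CH2Cl2, −78 °C → rt; H2O
Reagents that add atoms: none
Why: Lewis-acid cleavage of aryl methyl ethers, in which BBr3 coordinates each methoxy oxygen and bromide removes the methyl group by SN2 attack while the aryl bromide is inert.

Step 4
Reactants: 6 7-(tert-butyldimethylsilyloxy)-2,2-dimethyl-2H-chromene-8-carboxylic acid; 8 2-bromo-5-methylbenzene-1,4-diol
Product: 10 2-bromo-4-hydroxy-5-methylphenyl 7-(tert-butyldimethylsilyloxy)-2,2-dimethyl-2H-chromene-8-carboxylate, via acid chloride 9 (not isolated)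
Conditions: 1-chloro-N,N,2-trimethylprop-1-en-1-amine (1.1 equiv), CH2Cl2, 0 °C → rt; then 8 (1.5 equiv), Et3N (1.3 equiv), DMAP (cat.), CH2Cl2, 0 °C → rt
Reagents that add atoms: none
Why: Acid chloride formation under neutral conditions (Ghosez reagent) followed by DMAP-catalysed O-acylation, in which the phenol ortho to bromine, the more acidic of the two, is the one converted by triethylamine into the phenoxide and acylated, with 8 in excess to suppress double acylation.

Step 5
Reactants: 10 2-bromo-4-hydroxy-5-methylphenyl 7-(tert-butyldimethylsilyloxy)-2,2-dimethyl-2H-chromene-8-carboxylate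
Product: 11 2-bromo-5-methyl-4-[(3-methylbut-2-en-1-yl)oxy]phenyl 7-(tert-butyldimethylsilyloxy)-2,2-dimethyl-2H-chromene-8-carboxylate
Conditions: 3-methylbut-2-en-1-ol (1.3 equiv), PPh3 (1.3 equiv), DIAD (1.3 equiv), THF, 0 °C → rt
Reagents that add atoms: 3-methylbut-2-en-1-ol, CC(C)=CCO
Why: Mitsunobu etherification, in which the remaining phenol protonates the betaine and displaces the activated primary allylic alcohol by SN2 under neutral conditions that leave the aryl ester and the aryl silyl ether untouched.

Step 6
Reactants: 11 2-bromo-5-methyl-4-[(3-methylbut-2-en-1-yl)oxy]phenyl 7-(tert-butyldimethylsilyloxy)-2,2-dimethyl-2H-chromene-8-carboxylate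
Product: 15 2-[7-(tert-butyldimethylsilyloxy)-2,2-dimethyl-2H-chromene-8-carbonyl]-3-hydroxy-5-methyl-6-[(3-methylbut-2-en-1-yl)oxy]benzaldehyde, via 3-lithio arene 12 (not isolated), via lithium hemiaminal alkoxide 13 (not isolated), via 2-lithio aryl ester 14 (not isolated)
Conditions: LiN(i-Pr)2 (1.1 equiv), THF, −78 °C; DMF (1.2 equiv), −78 °C; t-BuLi (3.3 equiv), −78 → −20 °C; aq. NH4Cl, then 10% citric acid
Reagents that add atoms: N,N-dimethylformamide, CN(C)C=O
Why: Directed ortho-lithiation removes the ring proton flanked by bromine and the prenyloxy group, formylation with DMF gives a lithium hemiaminal alkoxide that masks the aldehyde in situ, and bromine–lithium exchange then triggers an anionic Fries-type 1,3 O-to-C acyl shift of the ortho-lithiated aryl ester through a four-membered tetrahedral intermediate, which delivers the hindered ketone intramolecularly and frees the phenol before aqueous acid releases the aldehyde.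

Step 7
Reactants: 15 2-[7-(tert-butyldimethylsilyloxy)-2,2-dimethyl-2H-chromene-8-carbonyl]-3-hydroxy-5-methyl-6-[(3-methylbut-2-en-1-yl)oxy]benzaldehyde
Product: 16 3-hydroxy-2-(7-hydroxy-2,2-dimethyl-2H-chromene-8-carbonyl)-5-methyl-6-[(3-methylbut-2-en-1-yl)oxy]benzaldehyde
Conditions: n-Bu4NF (1.1 equiv), AcOH (1.1 equiv), THF, 0 °C
Reagents that add atoms: none
Why: Fluoride-mediated cleavage of the aryl silyl ether, driven by Si–F bond formation and buffered with acetic acid so that the aldehyde, the prenyl ether and the chromene are left alone; a silyl group that may have moved to the neighbouring phenol in step 6 would be removed as well.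

**Compound list**

1 | 5-hydroxy-2,2-dimethyl-4H-1,3-benzodioxin-4-one (acetonide of 2,6-dihydroxybenzoic acid) | CC1(C)OC(=O)c2c(O)cccc2O1 | starting material
2 | 5-(tert-butyldimethylsilyloxy)-2,2-dimethyl-4H-1,3-benzodioxin-4-one | CC1(C)OC(=O)c2c(O[Si](C)(C)C(C)(C)C)cccc2O1 | intermediate
3 | ethyl vinyl ether | C=COCC | starting material
4 | (propan-2-ylidene)[3-(tert-butyldimethylsilyloxy)-2-(trimethylsilyloxycarbonyl)phenyl]oxonium triflate | CC(C)=[O+]c1cccc(O[Si](C)(C)C(C)(C)C)c1C(=O)O[Si](C)(C)C.[O-]S(=O)(=O)C(F)(F)F | intermediate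
5 | trimethylsilyl 7-(tert-butyldimethylsilyloxy)-4-ethoxy-2,2-dimethylchromane-8-carboxylate (racemic) | CCOC1CC(C)(C)Oc2c1ccc(O[Si](C)(C)C(C)(C)C)c2C(=O)O[Si](C)(C)C | intermediate
6 | 7-(tert-butyldimethylsilyloxy)-2,2-dimethyl-2H-chromene-8-carboxylic acid | CC1(C)C=Cc2ccc(O[Si](C)(C)C(C)(C)C)c(C(=O)O)c2O1 | intermediate
7 | 1-bromo-2,5-dimethoxy-4-methylbenzene | COc1cc(Br)c(OC)cc1C | starting material
8 | 2-bromo-5-methylbenzene-1,4-diol | Cc1cc(O)c(Br)cc1O | intermediate
9 | 7-(tert-butyldimethylsilyloxy)-2,2-dimethyl-2H-chromene-8-carbonyl chloride | CC1(C)C=Cc2ccc(O[Si](C)(C)C(C)(C)C)c(C(=O)Cl)c2O1 | intermediate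
10 | 2-bromo-4-hydroxy-5-methylphenyl 7-(tert-butyldimethylsilyloxy)-2,2-dimethyl-2H-chromene-8-carboxylate | Cc1cc(OC(=O)c2c(O[Si](C)(C)C(C)(C)C)ccc3C=CC(C)(C)Oc23)c(Br)cc1O | intermediate
11 | 2-bromo-5-methyl-4-[(3-methylbut-2-en-1-yl)oxy]phenyl 7-(tert-butyldimethylsilyloxy)-2,2-dimethyl-2H-chromene-8-carboxylate | Cc1cc(OC(=O)c2c(O[Si](C)(C)C(C)(C)C)ccc3C=CC(C)(C)Oc23)c(Br)cc1OCC=C(C)C | intermediate
12 | 2-bromo-3-lithio-5-methyl-4-[(3-methylbut-2-en-1-yl)oxy]phenyl 7-(tert-butyldimethylsilyloxy)-2,2-dimethyl-2H-chromene-8-carboxylate | Cc1cc(OC(=O)c2c(O[Si](C)(C)C(C)(C)C)ccc3C=CC(C)(C)Oc23)c(Br)c([Li])c1OCC=C(C)C | intermediate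
13 | 2-bromo-3-[(dimethylamino)(lithiooxy)methyl]-5-methyl-4-[(3-methylbut-2-en-1-yl)oxy]phenyl 7-(tert-butyldimethylsilyloxy)-2,2-dimethyl-2H-chromene-8-carboxylate | Cc1cc(OC(=O)c2c(O[Si](C)(C)C(C)(C)C)ccc3C=CC(C)(C)Oc23)c(Br)c(C(O[Li])N(C)C)c1OCC=C(C)C | intermediate
14 | 3-[(dimethylamino)(lithiooxy)methyl]-2-lithio-5-methyl-4-[(3-methylbut-2-en-1-yl)oxy]phenyl 7-(tert-butyldimethylsilyloxy)-2,2-dimethyl-2H-chromene-8-carboxylate | Cc1cc(OC(=O)c2c(O[Si](C)(C)C(C)(C)C)ccc3C=CC(C)(C)Oc23)c([Li])c(C(O[Li])N(C)C)c1OCC=C(C)C | intermediate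
15 | 2-[7-(tert-butyldimethylsilyloxy)-2,2-dimethyl-2H-chromene-8-carbonyl]-3-hydroxy-5-methyl-6-[(3-methylbut-2-en-1-yl)oxy]benzaldehyde | CC(C)=CCOc1c(C)cc(O)c(C(=O)c2c(O[Si](C)(C)C(C)(C)C)ccc3c2OC(C)(C)C=C3)c1C=O | intermediate
16 | 3-hydroxy-2-(7-hydroxy-2,2-dimethyl-2H-chromene-8-carbonyl)-5-methyl-6-[(3-methylbut-2-en-1-yl)oxy]benzaldehyde | CC(C)=CCOc1c(C)cc(O)c(C(=O)c2c(O)ccc3c2OC(C)(C)C=C3)c1C=O | target

**Step count.** Total: 7 steps. Longest linear sequence: 6 steps (steps 1, 2, 4, 5, 6 and 7 from 1); step 3 supplies 8 for the convergent step 4.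

**Steps most likely to fail**

1. Step 2 (proposed new method). The ring-opening equilibrium may lie far on the side of the closed dioxinone, so that the vinyl ether is consumed by cationic oligomerisation before it traps the cation. The benzylic cation formed during loss of ethanol may also be intercepted by a second vinyl ether instead of losing a proton. The fallback uses known chemistry, sets out from 1 and returns at 6. Compound 1 is condensed with 3-methylbut-2-enal (cat. ethylenediammonium diacetate, toluene, reflux), which C-alkylates the position ortho to the phenol and para to the acetal oxygen and closes the pyran by oxa-6π-electrocyclisation. This gives the acetonide of 7-hydroxy-2,2-dimethyl-2H-chromene-8-carboxylic acid F1, with the dioxinone ring fused across C7–O and C8 of the chromene. KOH in THF–H2O, then acidification, gives 7-hydroxy-2,2-dimethyl-2H-chromene-8-carboxylic acid F2. TBSCl (2.5 equiv) and imidazole in DMF give tert-butyldimethylsilyl 7-(tert-butyldimethylsilyloxy)-2,2-dimethyl-2H-chromene-8-carboxylate F3. K2CO3 in MeOH–THF–H2O at 0 °C cleaves only the silyl ester and returns 6.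

2. Step 6. Three organolithium events share one flask. The ortho-bromoaryllithium may lose LiBr to an aryne if the temperature rises, tert-butyllithium is partly consumed by diisopropylamine and residual DMF, and the acyl shift onto the doubly ortho-substituted benzoate may be slower than protonation of the aryllithium. The fallback replaces the in situ masking by an isolated acetal, so that formylation and acyl shift become separate, purified operations; it sets out from 11 and returns at 15. LiN(i-Pr)2 in THF at −78 °C, DMF and aqueous work-up give 2-bromo-3-formyl-5-methyl-4-[(3-methylbut-2-en-1-yl)oxy]phenyl 7-(tert-butyldimethylsilyloxy)-2,2-dimethyl-2H-chromene-8-carboxylate F4. HC(OMe)3 with catalytic PPTS in MeOH gives its dimethyl acetal F5. t-BuLi (2.1 equiv) in THF, −78 → −20 °C, effects exchange and acyl shift to the dimethyl acetal of 15, F6. PPTS in acetone–H2O at rt releases the aldehyde and gives 15.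

3. Step 4. Discrimination between the two phenols of 8 may be poor and acylation by the doubly ortho-substituted acid chloride slow, which would give the isomeric and the doubly acylated esters. The fallback reverses the order and uses kinetic nucleophilicity instead of acidity; it sets out from 8 and returns at 11. The disodium salt of 8 (NaH, 2.1 equiv, DMF, 0 °C) is treated with 1-bromo-3-methylbut-2-ene (1.0 equiv); the more basic phenoxide next to the methyl group should be alkylated first, giving 2-bromo-5-methyl-4-[(3-methylbut-2-en-1-yl)oxy]phenol F7. Its single phenol is then acylated with acid chloride 9 (Et3N, cat. DMAP, CH2Cl2) to give 11.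

**Further compounds**

F1 | step 2 | acetonide of 7-hydroxy-2,2-dimethyl-2H-chromene-8-carboxylic acid (2,2-dimethyl-1,3-dioxin-4-one ring fused across C7–O and C8 of the chromene) | CC1(C)Oc2ccc3C=CC(C)(C)Oc3c2C(=O)O1
F2 | step 2 | 7-hydroxy-2,2-dimethyl-2H-chromene-8-carboxylic acid | CC1(C)C=Cc2ccc(O)c(C(=O)O)c2O1
F3 | step 2 | tert-butyldimethylsilyl 7-(tert-butyldimethylsilyloxy)-2,2-dimethyl-2H-chromene-8-carboxylate | CC1(C)C=Cc2ccc(O[Si](C)(C)C(C)(C)C)c(C(=O)O[Si](C)(C)C(C)(C)C)c2O1
F4 | step 6 | 2-bromo-3-formyl-5-methyl-4-[(3-methylbut-2-en-1-yl)oxy]phenyl 7-(tert-butyldimethylsilyloxy)-2,2-dimethyl-2H-chromene-8-carboxylate | Cc1cc(OC(=O)c2c(O[Si](C)(C)C(C)(C)C)ccc3C=CC(C)(C)Oc23)c(Br)c(C=O)c1OCC=C(C)C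
F5 | step 6 | 2-bromo-3-(dimethoxymethyl)-5-methyl-4-[(3-methylbut-2-en-1-yl)oxy]phenyl 7-(tert-butyldimethylsilyloxy)-2,2-dimethyl-2H-chromene-8-carboxylate | Cc1cc(OC(=O)c2c(O[Si](C)(C)C(C)(C)C)ccc3C=CC(C)(C)Oc23)c(Br)c(C(OC)OC)c1OCC=C(C)C
F6 | step 6 | [7-(tert-butyldimethylsilyloxy)-2,2-dimethyl-2H-chromen-8-yl]{2-(dimethoxymethyl)-6-hydroxy-4-methyl-3-[(3-methylbut-2-en-1-yl)oxy]phenyl}methanone | CC(C)=CCOc1c(C)cc(O)c(C(=O)c2c(O[Si](C)(C)C(C)(C)C)ccc3c2OC(C)(C)C=C3)c1C(OC)OC
F7 | step 4 | 2-bromo-5-methyl-4-[(3-methylbut-2-en-1-yl)oxy]phenol | Cc1cc(O)c(Br)cc1OCC=C(C)C
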